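**Plan**
Labels: C1 (carbinol bearing C7H2OBz), C2 (C=O), C3 (CH2), C4 (CHOH), C5 (CHOBz), C6 (CHOH). O4, O5 and C7 lie on the upper face, O1 and O6 on the lower face.
Enabling feature: C3 is the only ring carbon without oxygen and sits between the C2 carbonyl and C4. Removing it leaves the cyclopentanone ring C2–C1–C6–C5–C4 with every oxygen already in place.
Cuts, in retrosynthetic order: O5–benzoyl and C4–O4 (back to the C3=C4 enone); C2–C3 and C3–C4 (C3 removed as CH2, C2–C4 restored); C1–O1 and C6–O6 (diol to alkene); C1–C7 (formaldehyde).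
Forward: the five-membered ring is bought, a cyclopropane C2–C3–C4 is fused onto its enol ether, and breaking the shared C2–C4 bond turns the bicyclo[3.1.0]hexane into the six-membered ring.
Stereochemistry: C5 comes from (R)-4-silyloxycyclopentenone, C1 and C6 from OsO4 addition anti to O5, and C4 from oxygen delivery through a boron tether on O5.

Key step: step 7

Remark: the face of cyclopropanation and the configuration of the transient C4 chloride are drawn as sterics suggest; both centres become sp2 in the ring expansion, so the outcome does not depend on them.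

Step 1
Reactants: 1 (R)-4-(tert-butyldimethylsilyloxy)cyclopent-2-en-1-one; 2 formaldehyde (37 % in water)
Product: 3 (R)-4-(tert-butyldimethylsilyloxy)-2-(hydroxymethyl)cyclopent-2-en-1-one
Conditions: aq. HCHO, PBu3 (10 mol %), MeOH–CHCl3, rt
Reagents that add atoms: formaldehyde, C=O
Why: Morita–Baylis–Hillman reaction in which the weakly basic phosphine adds reversibly at C6, the phosphonium enolate attacks formaldehyde through C1 to form C1–C7 and the catalyst leaves again, and since nothing basic enough to enolise towards C4 is present the C5 stereocentre should be kept.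

Step 2
Reactants: 3 (R)-4-(tert-butyldimethylsilyloxy)-2-(hydroxymethyl)cyclopent-2-en-1-one; 4 benzoyl chloride
Product: 5 [(R)-3-(tert-butyldimethylsilyloxy)-5-oxocyclopent-1-en-1-yl]methyl benzoate
Conditions: BzCl, pyridine, CH2Cl2, 0 °C
Reagents that add atoms: benzoyl chloride, O=C(Cl)c1ccccc1
Why: Ordinary acylation of a primary allylic alcohol with an acid chloride, run with pyridine alone because stronger nucleophilic catalysts could displace the activated allylic benzoate in an SN2′ sense.

Step 3
Reactants: 5 [(R)-3-(tert-butyldimethylsilyloxy)-5-oxocyclopent-1-en-1-yl]methyl benzoate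
Product: 6 [(1S,2S,3R)-3-(tert-butyldimethylsilyloxy)-1,2-dihydroxy-5-oxocyclopentyl]methyl benzoate
Conditions: OsO4 (2 mol %), NMO, citric acid, tBuOH–H2O, rt
Reagents that add atoms: osmium tetroxide, O=[Os](=O)(=O)=O (carrier of both oxygen atoms); N-methylmorpholine N-oxide, C[N+]1([O-])CCOCC1; water, O
Why: Upjohn dihydroxylation in its citric-acid-buffered form for electron-poor alkenes, in which OsO4 adds suprafacially to C1=C6 from the lower face, opposite the bulky O5 silyl ether on the neighbouring carbon, and so sets C1 (S) and C6 (S) cis to each other and trans to O5.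

Step 4
Reactants: 6 [(1S,2S,3R)-3-(tert-butyldimethylsilyloxy)-1,2-dihydroxy-5-oxocyclopentyl]methyl benzoate
Product: 7 [(3aS,6R,6aS)-6-(tert-butyldimethylsilyloxy)-2,2-dimethyl-4-oxotetrahydro-3aH-cyclopenta[d][1,3]dioxol-3a-yl]methyl benzoate
Conditions: Me2C(OMe)2, pyridinium p-toluenesulfonate (cat.), CH2Cl2, rt
Reagents that add atoms: 2,2-dimethoxypropane, COC(C)(C)OC
Why: Acid-catalysed transketalisation, in which the cis-1,2-diol on a five-membered ring closes readily to the cis-fused dioxolane that masks O1 and O6 to the end and stops benzoyl migration from O7.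

Step 5
Reactants: 7 [(3aS,6R,6aS)-6-(tert-butyldimethylsilyloxy)-2,2-dimethyl-4-oxotetrahydro-3aH-cyclopenta[d][1,3]dioxol-3a-yl]methyl benzoate
Product: 8 [(3aS,6R,6aS)-6-(tert-butyldimethylsilyloxy)-2,2-dimethyl-4-(trimethylsilyloxy)-6,6a-dihydro-3aH-cyclopenta[d][1,3]dioxol-3a-yl]methyl benzoate (C2=C4 silyl enol ether)
Conditions: TMSOTf, Et3N, CH2Cl2, −78 to 0 °C
Reagents that add atoms: trimethylsilyl triflate, C[Si](C)(C)OS(=O)(=O)C(F)(F)F
Why: Soft enolisation with silyl triflate and amine, in which quaternary C1 leaves C4 as the only site of deprotonation and silylation of the carbonyl oxygen before proton loss avoids a free enolate that could expel the β-silyloxy group at C5.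

Step 6
Reactants: 8 C2=C4 silyl enol ether; 9 diiodomethane
Product: 10 (1S,2S,3S,4R,5R)-2-(benzoyloxymethyl)-4-(tert-butyldimethylsilyloxy)-2,3-(isopropylidenedioxy)-1-(trimethylsilyloxy)bicyclo[3.1.0]hexane (cyclopropane CH2 = C3 on the lower face)
Conditions: Et2Zn, CH2I2, CH2Cl2, 0 °C to rt; pyridine then aq. NaHCO3 quench
Reagents that add atoms: diiodomethane, ICI
Why: Furukawa variant of the Simmons–Smith cyclopropanation, which favours electron-rich silyl enol ethers, with the carbenoid expected on the lower face away from OTBS and C7H2OBz and guided by the allylic ketal oxygen O1, although either face would serve because C2 and C4 lose their configuration in the next step.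

Step 7
Reactants: 10 (1S,2S,3S,4R,5R)-2-(benzoyloxymethyl)-4-(tert-butyldimethylsilyloxy)-2,3-(isopropylidenedioxy)-1-(trimethylsilyloxy)bicyclo[3.1.0]hexane
Product: 12 (4R,5S,6S)-6-(benzoyloxymethyl)-4-(tert-butyldimethylsilyloxy)-5,6-(isopropylidenedioxy)cyclohex-2-en-1-one, via chloro ketone 11 (not isolated)
Conditions: FeCl3 (2.5 equiv), pyridine (1 equiv), DMF, 0 °C to rt; aqueous work-up, then NaOAc, MeOH, 40 °C
Reagents that add atoms: iron trichloride, Cl[Fe](Cl)Cl (supplies the chlorine of 11; none of its atoms remain in 12)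
Why: Trivalent iron takes one electron from the siloxycyclopropane, chloride strips the trimethylsilyl group, and the cyclopropyloxy radical relieves its strain by β-scission of the bond shared by both rings (C2–C4), giving the C2 ketone and a secondary C4 radical that abstracts chlorine from a second FeCl3, after which acetate removes the acidic C3–H and chloride leaves (E1cB) to give the C3=C4 enone. This is the Ito–Saegusa ring expansion of 1-siloxybicyclo[n.1.0]alkanes to 2-cycloalkenones. The six-membered ring is not made by cyclisation but by enlargement of the five-membered ring when the zero-atom bridge of the bicyclo[3.1.0]hexane is cut, so no new C–C bond and no closure mode is involved. No lasting stereocentre is created, since C2 and C4 of 10 and the transient C4–Cl centre of 11 all end up sp2, while C1, C5 and C6 are untouched. The step needs endocyclic (C2–C4) rather than exocyclic (C2–C3) cleavage, which is secured because the former gives a secondary instead of a primary radical and opens both strained rings at once, and quaternary C1 leaves C3 as the only site for the eliminating deprotonation. FeCl3 complexed by DMF and buffered with pyridine is a weak Lewis acid and acetate a weak base, so ketal, silyl ether and benzoate should survive and the enone should not enolise vinylogously towards aromatisation.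

Step 8
Reactants: 12 (4R,5S,6S)-6-(benzoyloxymethyl)-4-(tert-butyldimethylsilyloxy)-5,6-(isopropylidenedioxy)cyclohex-2-en-1-one
Product: 13 (4R,5S,6S)-6-(benzoyloxymethyl)-4-hydroxy-5,6-(isopropylidenedioxy)cyclohex-2-en-1-one
Conditions: HF·pyridine, THF, 0 °C to rt
Reagents that add atoms: none
Why: Fluoride-driven silyl ether cleavage under mildly acidic conditions, which spares ketal and benzoate and avoids a free alkoxide that could start vinylogous enolisation.

Step 9
Reactants: 13 (4R,5S,6S)-6-(benzoyloxymethyl)-4-hydroxy-5,6-(isopropylidenedioxy)cyclohex-2-en-1-one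
Product: 15 (2S,3S,4R,5R)-2-(benzoyloxymethyl)-4,5-dihydroxy-2,3-(isopropylidenedioxy)cyclohexan-1-one, via phenylboronate 14 (not isolated)
Conditions: PhB(OH)2 (1.5 equiv), Et3N (20 mol %), 4 Å MS, toluene, 40 °C; then 30 % H2O2, pH 7 buffer, THF, 0 °C
Reagents that add atoms: phenylboronic acid, OB(O)c1ccccc1
Why: Boronic-acid-tethered oxa-Michael addition as known for γ-hydroxy enones, in which O5 forms the boronic hemiester, amine coordination makes the remaining B–OH nucleophilic and its 5-exo-trig attack on C4 can only occur on the face carrying O5 (also the axial trajectory of the favoured half-chair), which sets C4 (R) with O4 cis to O5 before buffered peroxide removes boron.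

Step 10
Reactants: 15 (2S,3S,4R,5R)-2-(benzoyloxymethyl)-4,5-dihydroxy-2,3-(isopropylidenedioxy)cyclohexan-1-one; 4 benzoyl chloride
Product: 16 (2S,3S,4R,5R)-4-(benzoyloxy)-2-(benzoyloxymethyl)-5-hydroxy-2,3-(isopropylidenedioxy)cyclohexan-1-one
Conditions: BzCl (1.1 equiv), Ph2BOCH2CH2NH2 (10 mol %), iPr2NEt, MeCN, 0 °C to rt
Reagents that add atoms: benzoyl chloride, O=C(Cl)c1ccccc1
Why: Borinic-acid-catalysed regioselective acylation of a cis-1,2-diol, relying on the chair that avoids a 1,3-diaxial C7/O5 clash, in which O5 is equatorial and O4 axial, because the tetracoordinate borinate of such diols is acylated at the equatorial oxygen just as in the related stannylene acetal method.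

Step 11
Reactants: 16 (2S,3S,4R,5R)-4-(benzoyloxy)-2-(benzoyloxymethyl)-5-hydroxy-2,3-(isopropylidenedioxy)cyclohexan-1-one
Product: 17 (2S,3S,4R,5R)-4-(benzoyloxy)-2-(benzoyloxymethyl)-2,3,5-trihydroxycyclohexan-1-one (CNP0127041.1)
Conditions: CF3CO2H–H2O (9:1), CH2Cl2, 0 °C to rt
Reagents that add atoms: none
Why: Acid hydrolysis of the isopropylidene ketal at low temperature, under which benzoates should not migrate and the β-hydroxy ketone should not dehydrate, and which affects no stereocentre.

**Compound list**
1 | (R)-4-(tert-butyldimethylsilyloxy)cyclopent-2-en-1-one | O=C1C=C[C@H](O[Si](C)(C)C(C)(C)C)C1 | starting material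
2 | formaldehyde | C=O | starting material
3 | (R)-4-(tert-butyldimethylsilyloxy)-2-(hydroxymethyl)cyclopent-2-en-1-one | OCC1=C[C@H](O[Si](C)(C)C(C)(C)C)CC1=O | intermediate
4 | benzoyl chloride | O=C(Cl)c1ccccc1 | starting material
5 | [(R)-3-(tert-butyldimethylsilyloxy)-5-oxocyclopent-1-en-1-yl]methyl benzoate | O=C(OCC1=C[C@H](O[Si](C)(C)C(C)(C)C)CC1=O)c1ccccc1 | intermediate
6 | [(1S,2S,3R)-3-(tert-butyldimethylsilyloxy)-1,2-dihydroxy-5-oxocyclopentyl]methyl benzoate | O=C(OC[C@@]1(O)C(=O)C[C@@H](O[Si](C)(C)C(C)(C)C)[C@@H]1O)c1ccccc1 | intermediate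
7 | [(3aS,6R,6aS)-6-(tert-butyldimethylsilyloxy)-2,2-dimethyl-4-oxotetrahydro-3aH-cyclopenta[d][1,3]dioxol-3a-yl]methyl benzoate | O=C(OC[C@@]1(OC(C)(C)O2)C(=O)C[C@@H](O[Si](C)(C)C(C)(C)C)[C@@H]12)c1ccccc1 | intermediate
8 | [(3aS,6R,6aS)-6-(tert-butyldimethylsilyloxy)-2,2-dimethyl-4-(trimethylsilyloxy)-6,6a-dihydro-3aH-cyclopenta[d][1,3]dioxol-3a-yl]methyl benzoate | O=C(OC[C@@]1(OC(C)(C)O2)C(O[Si](C)(C)C)=C[C@@H](O[Si](C)(C)C(C)(C)C)[C@@H]12)c1ccccc1 | intermediate
9 | diiodomethane | ICI | starting material
10 | (1S,2S,3S,4R,5R)-2-(benzoyloxymethyl)-4-(tert-butyldimethylsilyloxy)-2,3-(isopropylidenedioxy)-1-(trimethylsilyloxy)bicyclo[3.1.0]hexane, cyclopropane CH2 syn to the ketal | O=C(OC[C@@]1(OC(C)(C)O2)[C@]3(O[Si](C)(C)C)C[C@@H]3[C@@H](O[Si](C)(C)C(C)(C)C)[C@@H]12)c1ccccc1 | intermediate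
11 | 2-(benzoyloxymethyl)-4-(tert-butyldimethylsilyloxy)-5-chloro-2,3-(isopropylidenedioxy)cyclohexan-1-one, chlorine at target C4 drawn trans to O5 | O=C(OC[C@@]1(OC(C)(C)O2)C(=O)C[C@H](Cl)[C@@H](O[Si](C)(C)C(C)(C)C)[C@@H]12)c1ccccc1 | intermediate
12 | (4R,5S,6S)-6-(benzoyloxymethyl)-4-(tert-butyldimethylsilyloxy)-5,6-(isopropylidenedioxy)cyclohex-2-en-1-one | O=C(OC[C@@]1(OC(C)(C)O2)C(=O)C=C[C@@H](O[Si](C)(C)C(C)(C)C)[C@@H]12)c1ccccc1 | intermediate
13 | (4R,5S,6S)-6-(benzoyloxymethyl)-4-hydroxy-5,6-(isopropylidenedioxy)cyclohex-2-en-1-one | O=C(OC[C@@]1(OC(C)(C)O2)C(=O)C=C[C@@H](O)[C@@H]12)c1ccccc1 | intermediate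
14 | cyclic phenylboronate of 15 (cis-fused 2-phenyl-1,3,2-dioxaborolane spanning O4 and O5) | O=C(OC[C@@]1(OC(C)(C)O2)C(=O)C[C@@H](O3)[C@@H](OB3c4ccccc4)[C@@H]12)c1ccccc1 | intermediate
15 | (2S,3S,4R,5R)-2-(benzoyloxymethyl)-4,5-dihydroxy-2,3-(isopropylidenedioxy)cyclohexan-1-one | O=C(OC[C@@]1(OC(C)(C)O2)C(=O)C[C@@H](O)[C@@H](O)[C@@H]12)c1ccccc1 | intermediate
16 | (2S,3S,4R,5R)-4-(benzoyloxy)-2-(benzoyloxymethyl)-5-hydroxy-2,3-(isopropylidenedioxy)cyclohexan-1-one | O=C(OC[C@@]1(OC(C)(C)O2)C(=O)C[C@@H](O)[C@@H](OC(=O)c3ccccc3)[C@@H]12)c1ccccc1 | intermediate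
17 | (2S,3S,4R,5R)-4-(benzoyloxy)-2-(benzoyloxymethyl)-2,3,5-trihydroxycyclohexan-1-one | O=C(OC[C@@]1(O)C(=O)C[C@@H](O)[C@@H](OC(=O)c2ccccc2)[C@@H]1O)c1ccccc1 | target

**Step count and risks**
Total steps: 11. Longest linear sequence: 11 (from 1).

Step 7. The outer C2–C3 bond may cleave in competition with the shared bond. Lewis acid may strip the ketal or the silyl ether. The product may enolise vinylogously and aromatise during the elimination.
The fallback inserts C3 by a polar 1,2-shift instead of a radical scission and sets out from ketone 7. Me3SiCHN2 with BF3·OEt2 in CH2Cl2 at −78 °C adds to C2. The less substituted C4 should migrate in preference to the quaternary, oxygen-bearing C1, giving the 3-trimethylsilyl cyclohexanone F1. Moist silica gel removes the carbon-bound silyl group to give the ring-enlarged cyclohexanone F2. TMSOTf and Et3N convert this, again with only one enolisable side, into the C2=C3 silyl enol ether F3. Saegusa–Ito oxidation with Pd(OAc)2 in MeCN then rejoins the route at enone 12. The same detour bypasses steps 5 and 6 if cyclopropanation of the crowded enol ether stalls.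

Step 9. The addition may be slow because a ring enone is less flexible than open-chain substrates. It may reverse when boron is taken off. The amine may trigger aromatisation of 13.
The fallback brings in O4 as an epoxide oxygen and sets out from 13. Hydroxyl-directed Weitz–Scheffer epoxidation uses tBuOOH with catalytic 1,8-diazabicyclo[5.4.0]undec-7-ene in CH2Cl2 at 0 °C. Hydrogen bonding to the free O5–H and the preference for axial attack both favour the upper face, so this should give the cis-epoxy alcohol F4. Na[PhSeB(OEt)3], made from PhSeSePh and NaBH4 in EtOH with AcOH, then cleaves the C3–O bond reductively and leaves O4 on C4. The route is rejoined at diol 15.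

Step 1. The phosphonium enolate or adventitious alkoxide may enolise towards C4 and expel silanolate, eroding enantiopurity or causing decomposition. Crowding at C6 may also slow catalyst addition.
The fallback attaches C7 by cross-coupling and sets out from 1. I2 and pyridine in CH2Cl2 give the (R)-2-iodo enone F5. Stille coupling with Bu3SnCH2OH under Pd(PPh3)4 in dioxane at 80 °C rejoins the route at alcohol 3.

**Further compounds**
F1 | step 7 | 2-(benzoyloxymethyl)-4-(tert-butyldimethylsilyloxy)-2,3-(isopropylidenedioxy)-6-(trimethylsilyl)cyclohexan-1-one, silyl group at target C3 drawn equatorial | O=C(OC[C@@]1(OC(C)(C)O2)C(=O)[C@@H]([Si](C)(C)C)C[C@@H](O[Si](C)(C)C(C)(C)C)[C@@H]12)c1ccccc1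
F2 | step 7 | (2S,3S,4R)-2-(benzoyloxymethyl)-4-(tert-butyldimethylsilyloxy)-2,3-(isopropylidenedioxy)cyclohexan-1-one | O=C(OC[C@@]1(OC(C)(C)O2)C(=O)CC[C@@H](O[Si](C)(C)C(C)(C)C)[C@@H]12)c1ccccc1
F3 | step 7 | C2=C3 trimethylsilyl enol ether of F2 | O=C(OC[C@@]1(OC(C)(C)O2)C(O[Si](C)(C)C)=CC[C@@H](O[Si](C)(C)C(C)(C)C)[C@@H]12)c1ccccc1
F4 | step 9 | 2,3-epoxy-6-(benzoyloxymethyl)-4-hydroxy-5,6-(isopropylidenedioxy)cyclohexan-1-one, epoxide oxygen on the upper face cis to O5 | O=C(OC[C@@]1(OC(C)(C)O2)C(=O)[C@H]3O[C@H]3[C@@H](O)[C@@H]12)c1ccccc1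
F5 | step 1 | (R)-4-(tert-butyldimethylsilyloxy)-2-iodocyclopent-2-en-1-one | O=C1C(I)=C[C@H](O[Si](C)(C)C(C)(C)C)C1
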